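**Retrosynthetic overview**

1. The target is a 4-aryl-1-tetralone: ring A is the 6,7-dimethoxybenzo ring, ring B the cyclohexanone (C1–C4, C4a, C8a), ring C the 3-hydroxy-4-methoxyphenyl group on C4.
2. Ring B is cut at C1–C8a and at C2–C3. This leaves a 1,1-diarylpropene (C3=C4, rings A and C both on C4) and the C1–C2 unit with its methyl group as 1-ethoxyprop-1-yne. Both bonds are made in one photoredox radical-cation [4+2] annulation.
3. Enabling feature: C4 carries rings A and C, so C3=C4 is an easily oxidised 1,1-diarylalkene whose radical cation takes a carbon nucleophile at C3 and leaves a stabilised radical at C4. C8a of ring A lies ortho to C4a and para to the C6 methoxy group, ready to trap the cation at C1. The ring C hydroxyl, as its acetate, keeps ring C out of the closure.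
4. The alkene comes from 3,4-dimethoxypropiophenone (ring A, C4, C3 and its methyl) by enol triflation and Suzuki–Miyaura coupling with the ring C boronic acid. Rings A and C are bought; ring B is formed last.
5. Stereocentres: C3 in the C–C bond formation (chiral counter-anion), C4 by hydrogen-atom transfer anti to the C3 methyl, C2 by equilibration; deacetylation ends the route.

Key step: step 4

Remark: tetralone numbering is used throughout (C1 = carbonyl carbon, C4 = carbon bearing ring C); the sense of induction of the chiral anion cannot be predicted, so the antipode of the IDPi acid that leads to (3R) is assumed to be used.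

**Step 1**
Reactants: 1 1-(3,4-dimethoxyphenyl)propan-1-one
Product: 2 (Z)-1-(3,4-dimethoxyphenyl)prop-1-en-1-yl trifluoromethanesulfonate
Conditions: KHMDS (1.1 equiv), THF, −78 °C; then PhNTf2 (1.1 equiv), −78 → 0 °C
Reagents that add atoms: N-phenylbis(trifluoromethanesulfonimide), O=S(=O)(N(c1ccccc1)S(=O)(=O)C(F)(F)F)C(F)(F)F
Why: Kinetic deprotonation of the aryl ethyl ketone should give the (Z)-potassium enolate, which is O-sulfonylated by the triflimide (enol triflate formation).

**Step 2**
Reactants: 2 (Z)-1-(3,4-dimethoxyphenyl)prop-1-en-1-yl trifluoromethanesulfonate; 3 (3-hydroxy-4-methoxyphenyl)boronic acid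
Product: 4 (E)-5-[1-(3,4-dimethoxyphenyl)prop-1-en-1-yl]-2-methoxyphenol
Conditions: Pd(PPh3)4 (3 mol%), Na2CO3 (3 equiv), DME/H2O, 70 °C
Reagents that add atoms: none
Why: Suzuki–Miyaura coupling of an alkenyl triflate with an arylboronic acid tolerates the free phenol and should proceed with retention of the alkene geometry.

**Step 3**
Reactants: 4 (E)-5-[1-(3,4-dimethoxyphenyl)prop-1-en-1-yl]-2-methoxyphenol
Product: 5 (Z)-5-[1-(3,4-dimethoxyphenyl)prop-1-en-1-yl]-2-methoxyphenyl acetate
Conditions: Ac2O (1.5 equiv), pyridine, DMAP (5 mol%), CH2Cl2, 0 °C → rt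
Reagents that add atoms: acetic anhydride, CC(=O)OC(C)=O
Why: O-Acetylation of the phenol (nucleophilic acyl substitution) turns the strong donor on ring C into a weak one, which is what keeps ring C out of the ring closure in step 4; the descriptor changes from E to Z only through the CIP priorities.

**Step 4**
Reactants: 5 (Z)-5-[1-(3,4-dimethoxyphenyl)prop-1-en-1-yl]-2-methoxyphenyl acetate; 6 1-ethoxyprop-1-yne
Product: 8 5-[(1R,2R,3S)-6,7-dimethoxy-2,3-dimethyl-4-oxo-1,2,3,4-tetrahydronaphthalen-1-yl]-2-methoxyphenyl acetate, via enol ether 7 (not isolated)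
Conditions: 9-mesityl-10-methylacridinium as its chiral IDPi (imidodiphosphorimidate) salt (5 mol%), PhSSPh (10 mol%), 6 (2 equiv), CH2Cl2, −40 °C, 450 nm LED; then 2 M HCl, THF, 40 °C
Reagents that add atoms: water, O
Why: Proposed new method: single-electron oxidation of the 1,1-diarylalkene of 5 by the excited acridinium gives a radical cation (the alkene geometry is lost) that, as a contact ion pair with the chiral IDPi anion, is attacked at C3 by the nucleophilic C2 of ynol ether 6 (anti-Markovnikov, C2–C3), which leaves the doubly benzylic radical at C4 and an α-ethoxyvinyl cation at C1. This digonal cation is trapped at once by C8a of the dimethoxy ring (C1–C8a; six-membered ring B closes in a 6-endo Friedel–Crafts mode onto the cationic carbon), and after loss of the proton the thiol gives a hydrogen atom to the now cyclic C4 radical and is regenerated by the reduced photocatalyst, so that the step is redox-neutral and ends at enol ether 7, which the acid work-up hydrolyses to ketone 8. The closest known reaction types are the electron-transfer [4+2] cyclodimerisation of 1,1-diarylethylenes to 4-aryltetralins (the same two kinds of bond), the acridinium/thiol anti-Markovnikov addition of nucleophiles to aryl alkene radical cations, and the chiral-anion-directed photoredox cyclopropanation of aryl alkene radical cations. C3 is set in the C2–C3 bond formation by the face of the radical cation that the chiral anion leaves open, C4 by the substrate, because the hydrogen atom reaches the almost flat ring anti to the pseudo-axial C3 methyl group (3,4-cis), and C2, sp2 in 7, only on hydrolysis and under thermodynamic control (2,3-trans). The step needs ring closure on the dimethoxy ring and not on ring C, secured by the acetate (no strong donor ortho or para to the open positions of ring C) and by the C6 methoxy group para to C8a, and it needs oxidation of 5 before 6 and before 7, for which the low potential of the bis(alkoxyaryl)alkene and a limited conversion have to serve.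

**Step 5**
Reactants: 8 5-[(1R,2R,3S)-6,7-dimethoxy-2,3-dimethyl-4-oxo-1,2,3,4-tetrahydronaphthalen-1-yl]-2-methoxyphenyl acetate
Product: 9 (2S,3R,4R)-4-(3-hydroxy-4-methoxyphenyl)-6,7-dimethoxy-2,3-dimethyl-3,4-dihydronaphthalen-1(2H)-one
Conditions: K2CO3 (0.5 equiv), MeOH (degassed), rt; then aq. NH4Cl
Reagents that add atoms: none
Why: Base-catalysed transesterification of the aryl acetate with methanol should set the phenol free, and the same base keeps the enolisable C2 at the thermodynamic 2,3-trans configuration (both methyl groups pseudo-equatorial, C4 aryl pseudo-axial), while C3 and C4 cannot enolise and stay untouched.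

**Compound list**

1 | 1-(3,4-dimethoxyphenyl)propan-1-one | CCC(=O)c1ccc(OC)c(OC)c1 | starting material
2 | (Z)-1-(3,4-dimethoxyphenyl)prop-1-en-1-yl trifluoromethanesulfonate | C/C=C(/c1ccc(OC)c(OC)c1)OS(=O)(=O)C(F)(F)F | intermediate
3 | (3-hydroxy-4-methoxyphenyl)boronic acid | COc1ccc(B(O)O)cc1O | starting material
4 | (E)-5-[1-(3,4-dimethoxyphenyl)prop-1-en-1-yl]-2-methoxyphenol | C/C=C(/c1ccc(OC)c(OC)c1)c1ccc(OC)c(O)c1 | intermediate
5 | (Z)-5-[1-(3,4-dimethoxyphenyl)prop-1-en-1-yl]-2-methoxyphenyl acetate | C/C=C(/c1ccc(OC)c(OC)c1)c1ccc(OC)c(OC(C)=O)c1 | intermediate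
6 | 1-ethoxyprop-1-yne | CC#COCC | starting material
7 | 5-[(1R,2R)-4-ethoxy-6,7-dimethoxy-2,3-dimethyl-1,2-dihydronaphthalen-1-yl]-2-methoxyphenyl acetate (not isolated) | COc1ccc([C@@H]2c3cc(OC)c(OC)cc3C(OCC)=C(C)[C@@H]2C)cc1OC(C)=O | intermediate
8 | 5-[(1R,2R,3S)-6,7-dimethoxy-2,3-dimethyl-4-oxo-1,2,3,4-tetrahydronaphthalen-1-yl]-2-methoxyphenyl acetate | COc1ccc([C@@H]2c3cc(OC)c(OC)cc3C(=O)[C@@H](C)[C@@H]2C)cc1OC(C)=O | intermediate
9 | (2S,3R,4R)-4-(3-hydroxy-4-methoxyphenyl)-6,7-dimethoxy-2,3-dimethyl-3,4-dihydronaphthalen-1(2H)-one | COc1ccc([C@@H]2c3cc(OC)c(OC)cc3C(=O)[C@@H](C)[C@@H]2C)cc1O | target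

**Step count**

Total step count: 5. Longest linear sequence: 5 steps (1 → 2 → 4 → 5 → 8 → 9).

**Steps most likely to fail**

1. Step 4 (Proposed new method).
   - What may go wrong: facial discrimination by the chiral anion in the C2–C3 bond formation may be poor. The distonic radical cation may close to a cyclobutene, or take its hydrogen atom before the ring has closed, which would lose the 3,4-cis control. The ynol ether may oligomerise under the acid that builds up, and the electron-rich enol ether may be oxidised further.
   - Fallback (known chemistry only), setting out from 5 and coming back at 8: a Giese-type reductive radical addition of tert-butyl 2-bromopropanoate to 5 [(Me3Si)3SiH, AIBN, PhH, 80 °C] should give tert-butyl 4-(3-acetoxy-4-methoxyphenyl)-4-(3,4-dimethoxyphenyl)-2,3-dimethylbutanoate F1 as a mixture of stereoisomers. Here the electrophilic α-ester radical adds to C3 and the diarylmethyl radical takes hydrogen from the silane. TFA in CH2Cl2 should cleave the ester to 4-(3-acetoxy-4-methoxyphenyl)-4-(3,4-dimethoxyphenyl)-2,3-dimethylbutanoic acid F2. TFAA in CH2Cl2 (intramolecular Friedel–Crafts acylation, which for the same electronic reason closes on the dimethoxy ring para to its C6 methoxy group) should give the tetralone acetate F3 as its 3,4-cis and 3,4-trans racemates. After equilibration of C2 with DBU, the 3,4-cis racemate would be separated by chromatography or crystallisation and resolved by preparative chromatography on a chiral stationary phase to give 8. This route gives up the stereocontrol of the key step and pays for it with separations.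

2. Step 2.
   - What may go wrong: hydrolysis of the electron-rich enol triflate back to ketone 1 in the aqueous base and protodeboronation of the electron-rich boronic acid 3 may outrun the coupling.
   - Fallback, setting out from 2 and coming back at 4: the roles of the partners are exchanged. Miyaura borylation of 2 under anhydrous conditions (B2pin2, PdCl2(PPh3)2, PPh3, KOPh, toluene, 50 °C) should give (E)-2-[1-(3,4-dimethoxyphenyl)prop-1-en-1-yl]-4,4,5,5-tetramethyl-1,3,2-dioxaborolane F4 with retention. Its Suzuki–Miyaura coupling with commercial 5-bromo-2-methoxyphenol (Pd(dppf)Cl2, K3PO4, dioxane/H2O, 80 °C) should give 4.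

3. Step 5.
   - What may go wrong: aerobic oxidation of the electron-rich phenoxide in basic methanol, and incomplete equilibration at C2.
   - Fallback, setting out from 8 and coming back at 9, without a new isolated compound: the two tasks are separated and the phenoxide is avoided. C2 is first equilibrated in 8 with a catalytic amidine base (DBU, CH2Cl2, rt). The acetyl group is then moved to an amine by aminolysis (pyrrolidine, CH2Cl2, 0 °C), which should set the neutral phenol 9 free.

**Further compounds**

F1 | step 4 | tert-butyl 4-(3-acetoxy-4-methoxyphenyl)-4-(3,4-dimethoxyphenyl)-2,3-dimethylbutanoate (mixture of stereoisomers) | CC(C(=O)OC(C)(C)C)C(C)C(c1ccc(OC)c(OC)c1)c1ccc(OC)c(OC(C)=O)c1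
F2 | step 4 | 4-(3-acetoxy-4-methoxyphenyl)-4-(3,4-dimethoxyphenyl)-2,3-dimethylbutanoic acid (mixture of stereoisomers) | CC(C(=O)O)C(C)C(c1ccc(OC)c(OC)c1)c1ccc(OC)c(OC(C)=O)c1
F3 | step 4 | 5-(6,7-dimethoxy-2,3-dimethyl-4-oxo-1,2,3,4-tetrahydronaphthalen-1-yl)-2-methoxyphenyl acetate (racemic, both relative configurations at the aryl-bearing carbon) | COc1ccc(C2c3cc(OC)c(OC)cc3C(=O)C(C)C2C)cc1OC(C)=O
F4 | step 2 | (E)-2-[1-(3,4-dimethoxyphenyl)prop-1-en-1-yl]-4,4,5,5-tetramethyl-1,3,2-dioxaborolane | C/C=C(/c1ccc(OC)c(OC)c1)B1OC(C)(C)C(C)(C)O1
F0 | step 5 | none | none
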